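Its constants are invented; no experiment stands behind them.

Four vessels, one catalyst round.

in all of them: free catalyst 15 mol%

| charge | substrate | time | remark |
|---|---|---|---|
| autumn | 0.032 M (fed, over 3.20 min) | 4.0 min | all but substrate at the start; substrate goes in evenly over 3.20 min, the run ends at 4.0 min |
| dawn | 0.032 M |  | one stirred flow tank at steady state, fed with the mixture as stated, mean residence time 12.0 min |
| winter | 0.032 M | 4.0 min | everything together in a closed stirred flask, run for 4.0 min |
| dusk | 0.032 M |  | a single well-mixed tank run continuously and read at steady state, 4.0 min in it on average |

    substrate + catalyst intermediate A → spent catalyst (k1 = 0.27 L mol⁻¹ s⁻¹)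
    catalyst intermediate B → free catalyst + target (k2 = 0.22 s⁻¹)
    target ⇌ isomer of the product (K3 = 2.5, k3 = 0.012 s⁻¹)
    catalyst intermediate A ⇌ catalyst intermediate B (K4 = 0.69, k4 = 0.094 s⁻¹)
    substrate + free catalyst ⇌ catalyst intermediate A (K5 = 16 L mol⁻¹, k5 = 9.9 L mol⁻¹ s⁻¹)

- a species is counted by the substrate in it: one spent catalyst counts as two
- the stated concentrations are those of everything mixed, before any reaction; amounts are the same in each set-up
- the feed brings no volume worth counting
- run time (autumn): 4.0 min

1. the set-up with the highest amount of target at the outlet or at the end, in percent of the substrate put in ("none" if the first two lie within 2 percentage points) (autumn / dawn / winter / dusk / none)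
2. amount of target at the outlet or at the end, in percent of the substrate put in, autumn
3. amount of target at the outlet or at the end, in percent of the substrate put in, dawn
4. amount of target at the outlet or at the end, in percent of the substrate put in, winter
5. amount of target at the outlet or at the end, in percent of the substrate put in, dusk

All amounts below are fractions of the substrate charge.

The end state comes first. At equilibrium, step 3 leaves target 28.6% of the pool, meaning target plus isomer of the product; this is the equilibrium share. The pool relaxes with a half-life of 0.688 min, shorter than the 4.0 min run. In a tank, outflow competes with step 3, so the share stands higher: 34.0% in dawn and 42.8% in dusk.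

Then comes the speed. My crude reckoning holds step 5 at equilibrium, ignores catalyst loss, and lets intermediate A pass on at 3.48 min⁻¹. Substrate then falls pseudo-first-order at 0.177 min⁻¹. That fills the pool to 68.0% in dawn and 41.4% in dusk. Share times pool gives 23.1% for dawn and 17.7% for dusk. Taking the equilibrium share as a floor gives at least 14.5% for winter. For autumn, counted from the mean time after dosing, the floor is 9.88%. My choice is dawn.

The forecast also names dawn, with 20.9% there, 15.8% for autumn, 15.8% for winter and 14.5% for dusk, on the ground that “its longer time gives far more conversion, which outweighs the extra isomerisation”.

The simulation gives dawn: autumn 15.2%, dawn 20.9%, winter 16.8%, dusk 14.2%. The forecast's tie between autumn and winter opens to 1.6 percentage points, inside its ranges.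

In autumn, substrate entered until 3.20 min, while step 3 was already carrying target to isomer of the product, which read 9.30% then. At 4.00 min, the pool in autumn read 29.8%, so the equilibrium share of it gives 8.52%, and target stood higher, at 15.2%.

Autumn read at 10 min holds a pool of 65.3%, so the equilibrium share gives 18.7%. The computed target is higher, at 21.6%, which is 33.2% of that pool.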